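A target molecule in the south flask has 1.84 lifetimes to get through in the run. This is the lifetime count: the side step's rate constant times the charged starting material times the run time.

    starting material + free enzyme ⇌ first complex (K1 = 310 M⁻¹, k1 = 990 M⁻¹ s⁻¹)
    first complex ⇌ loaded enzyme + first product (K2 = 0.027 M, k2 = 0.15 s⁻¹)
    second substrate + loaded enzyme ⇌ second complex (K3 = 100 M⁻¹, k3 = 42 M⁻¹ s⁻¹)
    second complex ⇌ free enzyme + target (K4 = 0.0074 M, k4 = 0.22 s⁻¹)
    starting material + target → side product (k5 = 0.0034 M⁻¹ s⁻¹)
    2 second complex ⇌ resting dimer, settled at all times (K6 = 1.0 × 10⁷ M⁻¹)

| setting | south | north-east | south-west | west | north-west |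
|---|---|---|---|---|---|
| starting material | 3.0 mM | 10 mM | 30 mM | 100 mM | 250 mM |
| second substrate | 2.50 equiv | 2.50 equiv | 2.50 equiv | 2.50 equiv | 2.50 equiv |
| free enzyme | 0.012 mol% | 0.012 mol% | 0.012 mol% | 0.012 mol% | 0.012 mol% |
| time | 50 h | 50 h | 50 h | 50 h | 50 h |

- percent here means starting material units held: one side product or resting dimer counts as two
- two of one species on the left: rate k times its square, two consumed each time
- "hardly changes" means that all values lie within two and a half points (for a concentration: within two and a half percent of the largest)
- run time (south): 50 h

- [target] at the end for south, north-east, south-west, west, north-west, in this order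
- the shape of the row from first to last (rises, then falls / falls all the way / falls, then rises / hardly changes / rises all the way)

1. While starting material stays near its charge, the side step is pseudo-first-order in target, and one lifetime in south is 27.2 h.

2. Work with what is left, not with what is made. If target forms at an even pace, the kept fraction of everything made is (1 − e^(−count))/count, which is 45.8% for south.

3. The count grows with the charge. In north-west it is 153, so the kept fraction sinks to 0.654%.

4. One number is not enough, since a fraction says nothing about the amount made. The catalyst charge follows the starting material, but the pairing number, dimer constant times catalyst charged, goes from 3.60 in south to 300 in north-west. Where pairing is strong, unpaired catalyst grows about as the square root of its charge.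

5. From south to north-east the kept fraction drops 2.81-fold while the catalyst charge grows 3.33-fold, so target can rise there. From south to north-west the fraction drops 70.0-fold against a square-root gain of 9.13, so target should fall. My reckoning stops at that shape, a rise and then a fall, and gives no row.

6. The forecast goes further, with 0.95 mM, 1.6 mM, 2.4 mM, 0.95 mM and 0.46 mM, shape rises, then falls, on the ground that at high loading “target sits at a quasi-steady level”.

7. The flasks give 0.924 mM, 2.04 mM, 2.21 mM, 0.968 mM and 0.471 mM: rises, then falls.

In south at 20.9 h, target is made, net, 2.28 times as fast as it is used up, and at the end 0.924 mM stands against 1.50 mM of first product, a kept fraction of 61.6%, more than the 45.8% reckoned at full charge, with 31% of the starting material left. In north-west, multiplying the count by the 63% of starting material left and taking one over the result gives a kept fraction of 1.03%, which on 46.0 mM of first product makes 0.475 mM, and the flask holds 0.471 mM.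

The constants were drawn at random within sensible limits; the run is a simulation.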